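**Plan**
- **Locants.** The target is numbered as a spiro[5.5]undeca-1,4-dien-3-one: C1(OMe)=C2H–C3(=O)–C4(OMe)=C5H–C6 (spiro); C7 Et, C8 Me, C9 Ar, C10 Me, C11 Ar. Ar = 2,4,5-trimethoxyphenyl.
- **Cuts.** First the methyl shift from O on C3 to O on C1 (28 ⇒ linear dienone 26). Then C4=C5 and C1–C6 together (26 ⇒ iodomethylidene-cyclohexane 18 + methyl semisquarate 21). Then C5 (⇒ ketone 14), C11–Ar, the C8 methyl and C9–Ar (⇒ enone 5), whose ring comes from crotonaldehyde and a β-keto ester.
- **Enabling feature.** Ring atoms C4(O)–C3(O)–C2(H)–C1(O) carry the oxygen pattern of a semisquaric ester, and C5=C6 is a vinyl unit exocyclic to the cyclohexane. A temporary four-membered ring can therefore be attached at C5, opened to a ketene and closed on C6.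
- **Forward order.** Cyclohexene ring (step 1), substituents and reduction (steps 2–9), C5 (steps 10–12), dienone ring in one operation (step 14), methyl shift (step 15).
- **Stereochemistry.** C10 comes from an iminium-catalysed Michael addition. C9 and C11 are set α to a ketone and take the equatorial position. C7 and C8 come from an OH-directed hydrogenation. C6 comes from equatorial ring closure, because the axial face is blocked by the axial C8 methyl.

Key step: step 14

Assumption: the target string encodes no rotamer about the aryl–cyclohexane bonds, so these are treated as equilibrating, and tert-butyl 3-oxohexanoate is taken as a catalogue compound.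

Step 1
Reactants: 1 (E)-but-2-enal; 2 tert-butyl 3-oxohexanoate
Product: 5 (5S)-2-ethyl-5-methylcyclohex-2-en-1-one, via Michael adduct 3 (not isolated), via keto ester 4 (not isolated)
Conditions: (R)-α,α-diphenylprolinol trimethylsilyl ether (10 mol %), PhCO2H (10 mol %), neat, 23 °C; then TsOH·H2O (20 mol %), toluene, 80 °C
Reagents that add atoms: none
Why: Iminium-catalysed asymmetric Michael addition of the β-keto ester sets the methyl-bearing stereocentre (the silyloxydiphenylmethyl group of the (R)-catalyst shields one face of the E-iminium ion), and the acid stage effects intramolecular aldol condensation through the γ-methylene group, tert-butyl ester cleavage and decarboxylation.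

Step 2
Reactants: 5 (5S)-2-ethyl-5-methylcyclohex-2-en-1-one
Product: 6 [(3S)-6-ethyl-3-methylcyclohexa-1,5-dien-1-yl]oxy(trimethyl)silane
Conditions: LiN(i-Pr)2, THF, −78 °C; Me3SiCl, −78 → 0 °C
Reagents that add atoms: chlorotrimethylsilane, C[Si](C)(C)Cl
Why: Kinetic α′-deprotonation of a cyclohexenone followed by O-silylation gives the cross-conjugated silyl dienol ether regiospecifically and leaves the stereocentre untouched.

Step 3
Reactants: 6 silyl dienol ether; 7 1-bromo-2,4,5-trimethoxybenzene
Product: 8 (5S,6S)-2-ethyl-5-methyl-6-(2,4,5-trimethoxyphenyl)cyclohex-2-en-1-one (aryl trans to methyl)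
Conditions: Pd2(dba)3 (cat.), P(t-Bu)3, Bu3SnF, toluene, 85 °C
Reagents that add atoms: none
Why: Palladium-catalysed α-arylation of a silyl enol ether by way of its tin enolate couples only at the enol carbon, and the new α-aryl centre is epimerisable and should settle trans to the neighbouring methyl group.

Step 4
Reactants: 8 α′-aryl enone
Product: 9 (5S,6S)-2-ethyl-1,5-dimethyl-6-(2,4,5-trimethoxyphenyl)cyclohex-2-en-1-ol (carbinol epimers)
Conditions: CeCl3, MeLi, THF, −78 °C
Reagents that add atoms: methyllithium, [Li]C
Why: Organocerium 1,2-addition avoids enolisation of the acidic α-aryl ketone and conjugate addition, and the carbinol configuration is irrelevant because this carbon becomes sp2 in step 5.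

Step 5
Reactants: 9 tertiary allylic alcohol
Product: 10 (4R,5S)-2-ethyl-3,5-dimethyl-4-(2,4,5-trimethoxyphenyl)cyclohex-2-en-1-one
Conditions: C5H5NH[CrO3Cl], 4 Å molecular sieves, CH2Cl2, 23 °C
Reagents that add atoms: pyridinium chlorochromate, [O-][Cr](=O)(=O)Cl.c1cc[nH+]cc1
Why: Dauben–Michno oxidative 1,3-transposition, in which the chromate ester of the tertiary allylic alcohol undergoes a [3,3] shift and is oxidised to the transposed tetrasubstituted enone without touching the two stereocentres.

Step 6
Reactants: 10 tetrasubstituted enone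
Product: 11 (1R,4R,5S)-2-ethyl-3,5-dimethyl-4-(2,4,5-trimethoxyphenyl)cyclohex-2-en-1-ol
Conditions: NaBH4, CeCl3·7H2O, MeOH, 0 °C
Reagents that add atoms: none
Why: Luche 1,2-reduction, in which hydride arrives axially as in carvone to cis-carveol, so the hydroxyl group should end cis to the C5 methyl group and trans to the aryl group.

Step 7
Reactants: 11 allylic alcohol
Product: 12 (1R,2R,3R,4R,5S)-2-ethyl-3,5-dimethyl-4-(2,4,5-trimethoxyphenyl)cyclohexan-1-ol
Conditions: [Ir(cod)(PCy3)(py)]PF6 (cat.), H2 (pressure), CH2Cl2, 23 °C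
Reagents that add atoms: none
Why: Hydroxyl-directed homogeneous hydrogenation, in which the cationic iridium complex binds the allylic OH and delivers both hydrogens to that face of the tetrasubstituted alkene, placing ethyl and methyl cis to each other and cis to the aryl group.

Step 8
Reactants: 12 cyclohexanol
Product: 13 (2R,3R,4R,5S)-2-ethyl-3,5-dimethyl-4-(2,4,5-trimethoxyphenyl)cyclohexan-1-one
Conditions: Dess–Martin periodinane, CH2Cl2, 23 °C
Reagents that add atoms: none
Why: Dess–Martin oxidation under neutral conditions returns the ketone, and the α-ethyl centre already occupies its more stable equatorial position.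

Step 9
Reactants: 13 ketone; 7 1-bromo-2,4,5-trimethoxybenzene
Product: 14 (2R,3R,4S,5R,6R)-2-ethyl-3,5-dimethyl-4,6-bis(2,4,5-trimethoxyphenyl)cyclohexan-1-one
Conditions: Pd2(dba)3 (cat.), XPhos, NaOt-Bu, toluene, 80 °C
Reagents that add atoms: none
Why: Buchwald–Hartwig-type ketone α-arylation takes the methylene rather than the methine α-carbon, and under the basic conditions the new α-aryl centre equilibrates to the equatorial position, trans to the adjacent methyl group.

Step 10
Reactants: 14 diaryl ketone
Product: 15 methyl enol ether (1-methoxymethylidene analogue of 14; E/Z mixture; ring centres unchanged in space)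
Conditions: Ph3P(CH2OMe)Cl (excess), KOt-Bu, THF, 0 °C → reflux
Reagents that add atoms: (methoxymethyl)triphenylphosphonium chloride, COC[P+](c1ccccc1)(c1ccccc1)c1ccccc1.[Cl-]
Why: Wittig alkoxymethylenation with excess non-stabilised ylide, because enolisation of the α-aryl ketone is reversible; both α-centres are already in their thermodynamic positions and the alkene geometry is of no consequence.

Step 11
Reactants: 15 methyl enol ether
Product: 17 hydrazone of aldehyde 16, via aldehyde 16 (not isolated)
Conditions: 2 M HCl, THF, 23 °C; then Et3N, N2H4·H2O (excess), EtOH, 60 °C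
Reagents that add atoms: hydrazine hydrate, NN.O; water, O
Why: Acid hydrolysis of the enol ether followed by hydrazone formation with excess hydrazine, and the formyl-bearing carbon becomes sp2 again in step 12, so its configuration does not matter.

Step 12
Reactants: 17 hydrazone
Product: 18 exocyclic vinyl iodide (1-iodomethylidene analogue of 14; E/Z mixture)
Conditions: I2, 1,1,3,3-tetramethylguanidine, Et2O/THF, 0 → 23 °C
Reagents that add atoms: iodine, II
Why: Barton vinyl iodide synthesis, in which iodine oxidises the hydrazone to an α-iodo cation equivalent that loses the tertiary α-proton to give the trisubstituted iodoalkene.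

Step 13
Reactants: 19 dimethyl squarate
Product: 21 methyl semisquarate (3-methoxycyclobut-3-ene-1,2-dione), via hydroxycyclobutenone 20 (not isolated)
Conditions: LiAlH(Ot-Bu)3, THF, −20 °C; then HCl, CH2Cl2, 23 °C
Reagents that add atoms: none
Why: Selective 1,2-reduction of one squarate carbonyl followed by acid-induced allylic transposition with loss of methanol is the standard entry to semisquaric esters.

Step 14
Reactants: 18 exocyclic vinyl iodide; 21 methyl semisquarate
Product: 26 (6S,7R,8S,9S,10R,11R)-7-ethyl-3,4-dimethoxy-8,10-dimethyl-9,11-bis(2,4,5-trimethoxyphenyl)spiro[5.5]undeca-2,4-dien-1-one, via vinyllithium 22 (not isolated), via lithium alkoxide 23 (not isolated), via cyclobutenone methyl ether 24 (not isolated), via dienylketene 25 (not isolated)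
Conditions: t-BuLi (2.0 equiv), Et2O, −78 °C; 21, THF, −78 °C; MeOTf (1.0 equiv), −78 → 0 °C; toluene added, ethers distilled off, 110 °C
Reagents that add atoms: tert-butyllithium, [Li]C(C)(C)C; methyl triflate, COS(=O)(=O)C(F)(F)F
Why: The vinyllithium adds 1,2 to the ketone-like carbonyl of 21 (the other carbonyl is deactivated as a vinylogous ester), which makes the =CH–C(OMe) sigma bond, and methyl triflate caps the alkoxide. On heating, the cyclobutenone opens by a conrotatory four-electron electrocyclic reaction in which the methoxy donor rotates outward and the alkenyl group inward, giving the Z-dienylketene 25. This closes by a disrotatory six-electron electrocyclisation of the ketene carbon onto the fully substituted alkene carbon, which forms the six-membered ring, the bond to the spiro carbon and the ring CH=C(OMe) double bond, and the product must remain a cyclohexa-2,4-dienone because that terminus bears no hydrogen. The closest known reaction type is the Moore ring expansion of 4-alkenylcyclobutenones, and closure of a dienylketene onto a β,β-disubstituted terminus is the ring-forming event of the chromium-carbene cyclohexadienone annulation. The only new stereocentre, the spiro carbon, is set by the alkene face that the ketene carbon reaches: the chair holds the future C8 methyl axial and 1,3 to the spiro carbon, so the axial face is blocked, the new bond forms equatorially and the =CH arm ends axial as in the target. Both alkene isomers of 18 converge because the CH carbon becomes a ring sp2 atom, and the carbinol stereocentre of 24 is erased in the ring opening.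

Step 15
Reactants: 26 linearly conjugated spirodienone
Product: 28 tatanan B, via cyclohexadienyl cation triflate 27 (not isolated)
Conditions: MeOTf (1.2 equiv), 2,6-di-tert-butyl-4-methylpyridine, CH2Cl2, 0 → 23 °C; then NaI, acetone, 0 °C
Reagents that add atoms: methyl triflate, COS(=O)(=O)C(F)(F)F
Why: Proposed new method: the carbonyl oxygen of the vinylogous ester in 26 is the most nucleophilic site, so methyl triflate should O-methylate it to cation 27, which is the ipso σ-complex of a 2,4,5-trimethoxyphenyl ring; iodide should then remove by SN2 the methyl group on the oxygen para to the spiro carbon, which bears most of the charge and is the less shielded, unveiling the cross-conjugated dienone without touching the spiro centre; the closest known reaction types are O-alkylation of 3-alkoxyenones with Meerwein-type reagents and the dealkylation of para-methoxy σ-complexes that ends ipso-cyclisations to spirodienones.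

**Compound list**
1 | (E)-but-2-enal | C/C=C/C=O | starting material
2 | tert-butyl 3-oxohexanoate | CCCC(=O)CC(=O)OC(C)(C)C | starting material
3 | tert-butyl 2-butanoyl-(3S)-3-methyl-5-oxopentanoate (C2 epimers) | CCCC(=O)C(C(=O)OC(C)(C)C)[C@@H](C)CC=O | intermediate
4 | tert-butyl (6S)-3-ethyl-6-methyl-2-oxocyclohex-3-ene-1-carboxylate (C1 epimers) | CCC1=CC[C@H](C)C(C(=O)OC(C)(C)C)C1=O | intermediate
5 | (5S)-2-ethyl-5-methylcyclohex-2-en-1-one | CCC1=CC[C@H](C)CC1=O | intermediate
6 | [(3S)-6-ethyl-3-methylcyclohexa-1,5-dien-1-yl]oxy(trimethyl)silane | CCC1=CC[C@H](C)C=C1O[Si](C)(C)C | intermediate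
7 | 1-bromo-2,4,5-trimethoxybenzene | COc1cc(OC)c(OC)cc1Br | starting material
8 | (5S,6S)-2-ethyl-5-methyl-6-(2,4,5-trimethoxyphenyl)cyclohex-2-en-1-one | CCC1=CC[C@H](C)[C@@H](c2cc(OC)c(OC)cc2OC)C1=O | intermediate
9 | (5S,6S)-2-ethyl-1,5-dimethyl-6-(2,4,5-trimethoxyphenyl)cyclohex-2-en-1-ol (C1 epimers) | CCC1=CC[C@H](C)[C@@H](c2cc(OC)c(OC)cc2OC)C1(C)O | intermediate
10 | (4R,5S)-2-ethyl-3,5-dimethyl-4-(2,4,5-trimethoxyphenyl)cyclohex-2-en-1-one | CCC1=C(C)[C@H](c2cc(OC)c(OC)cc2OC)[C@@H](C)CC1=O | intermediate
11 | (1R,4R,5S)-2-ethyl-3,5-dimethyl-4-(2,4,5-trimethoxyphenyl)cyclohex-2-en-1-ol | CCC1=C(C)[C@H](c2cc(OC)c(OC)cc2OC)[C@@H](C)C[C@H]1O | intermediate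
12 | (1R,2R,3R,4R,5S)-2-ethyl-3,5-dimethyl-4-(2,4,5-trimethoxyphenyl)cyclohexan-1-ol | CC[C@@H]1[C@H](C)[C@H](c2cc(OC)c(OC)cc2OC)[C@@H](C)C[C@H]1O | intermediate
13 | (2R,3R,4R,5S)-2-ethyl-3,5-dimethyl-4-(2,4,5-trimethoxyphenyl)cyclohexan-1-one | CC[C@@H]1[C@H](C)[C@H](c2cc(OC)c(OC)cc2OC)[C@@H](C)CC1=O | intermediate
14 | (2R,3R,4S,5R,6R)-2-ethyl-3,5-dimethyl-4,6-bis(2,4,5-trimethoxyphenyl)cyclohexan-1-one | CC[C@@H]1[C@H](C)[C@H](c2cc(OC)c(OC)cc2OC)[C@@H](C)[C@H](c2cc(OC)c(OC)cc2OC)C1=O | intermediate
15 | 1-(methoxymethylidene) analogue of 14, E/Z mixture, ring centres as in 14 | CC[C@@H]1[C@H](C)[C@H](c2cc(OC)c(OC)cc2OC)[C@@H](C)[C@H](c2cc(OC)c(OC)cc2OC)C1=COC | intermediate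
16 | (1S,2R,3S,4S,5R,6S)-2-ethyl-3,5-dimethyl-4,6-bis(2,4,5-trimethoxyphenyl)cyclohexane-1-carbaldehyde (formyl equatorial) | CC[C@@H]1[C@H](C)[C@H](c2cc(OC)c(OC)cc2OC)[C@@H](C)[C@H](c2cc(OC)c(OC)cc2OC)[C@H]1C=O | intermediate
17 | hydrazone of 16 | CC[C@@H]1[C@H](C)[C@H](c2cc(OC)c(OC)cc2OC)[C@@H](C)[C@H](c2cc(OC)c(OC)cc2OC)[C@H]1C=NN | intermediate
18 | 1-(iodomethylidene) analogue of 14, E/Z mixture, ring centres as in 14 | CC[C@@H]1[C@H](C)[C@H](c2cc(OC)c(OC)cc2OC)[C@@H](C)[C@H](c2cc(OC)c(OC)cc2OC)C1=CI | intermediate
19 | dimethyl squarate (3,4-dimethoxycyclobut-3-ene-1,2-dione) | COC1=C(OC)C(=O)C1=O | starting material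
20 | 4-hydroxy-2,3-dimethoxycyclobut-2-en-1-one | COC1=C(OC)C(O)C1=O | intermediate
21 | methyl semisquarate (3-methoxycyclobut-3-ene-1,2-dione) | COC1=CC(=O)C1=O | intermediate
22 | vinyllithium from 18 | CC[C@@H]1[C@H](C)[C@H](c2cc(OC)c(OC)cc2OC)[C@@H](C)[C@H](c2cc(OC)c(OC)cc2OC)C1=C[Li] | intermediate
23 | lithium 1-alkenyl-2-methoxy-4-oxocyclobut-2-en-1-olate (carbinol epimers) | CC[C@@H]1[C@H](C)[C@H](c2cc(OC)c(OC)cc2OC)[C@@H](C)[C@H](c2cc(OC)c(OC)cc2OC)C1=CC2(O[Li])C(OC)=CC2=O | intermediate
24 | 4-alkenyl-3,4-dimethoxycyclobut-2-en-1-one (C4 epimers) | CC[C@@H]1[C@H](C)[C@H](c2cc(OC)c(OC)cc2OC)[C@@H](C)[C@H](c2cc(OC)c(OC)cc2OC)C1=CC2(OC)C(OC)=CC2=O | intermediate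
25 | Z-dienylketene (3,4-dimethoxy-5-cyclohexylidenepenta-1,3-dien-1-one) | CC[C@@H]1[C@H](C)[C@H](c2cc(OC)c(OC)cc2OC)[C@@H](C)[C@H](c2cc(OC)c(OC)cc2OC)C1=C/C(OC)=C(OC)\C=C=O | intermediate
26 | (6S,7R,8S,9S,10R,11R)-7-ethyl-3,4-dimethoxy-8,10-dimethyl-9,11-bis(2,4,5-trimethoxyphenyl)spiro[5.5]undeca-2,4-dien-1-one | CC[C@@H]1[C@H](C)[C@H](c2cc(OC)c(OC)cc2OC)[C@@H](C)[C@H](c2cc(OC)c(OC)cc2OC)[C@]12C=C(OC)C(OC)=CC2=O | intermediate
27 | 1,3,4-trimethoxy spiro-cyclohexadienyl cation triflate (drawn as the C3 oxocarbenium form) | CC[C@@H]1[C@H](C)[C@H](c2cc(OC)c(OC)cc2OC)[C@@H](C)[C@H](c2cc(OC)c(OC)cc2OC)[C@]12C=C(OC)C(=[O+]C)C=C2OC.[O-]S(=O)(=O)C(F)(F)F | intermediate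
28 | tatanan B, (6S,7R,8S,9S,10R,11R)-7-ethyl-1,4-dimethoxy-8,10-dimethyl-9,11-bis(2,4,5-trimethoxyphenyl)spiro[5.5]undeca-1,4-dien-3-one | CC[C@@H]1[C@H](C)[C@H](c2cc(OC)c(OC)cc2OC)[C@@H](C)[C@H](c2cc(OC)c(OC)cc2OC)[C@]12C=C(OC)C(=O)C=C2OC | target

**Step count**
Total step count: 15. Longest linear sequence: 14 (steps 1–12, 14, 15). Step 13 is a one-step side branch.

**Steps most likely to fail**

Step 15 (labelled step). The methyl group may be lost from the wrong oxygen, which only regenerates 26. The cation may also suffer a 1,2-alkyl shift of the dienone–phenol type. The fallback uses known chemistry and sets out from 26. The vinylogous ester is saponified (LiOH, aqueous THF) to the vinylogous acid F1. O-methylation of this acid with trimethylsilyldiazomethane in toluene/MeOH gives both enol ethers. Compound 28 is separated by chromatography and the co-formed 26 is returned to the saponification. The route is rejoined at 28.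

Step 14. The hindered vinyllithium may add sluggishly, and above all the facial selectivity of the ketene closure may be poor, so that part of 25 closes on the axial face. The fallback sets out from 25 as formed in step 14. The spiro epimer F2 is separated and irradiated (365 nm, toluene, 23 °C). Linearly conjugated cyclohexadienones open photochemically to their dienylketenes, here 25 again. This ketene re-closes in the dark, so repeated separation and irradiation funnel material back to the route at 26.

Step 10. Enolisation of the hindered α-aryl ketone may outrun addition of the bulky ylide. The fallback sets out from 14. Chloromethyllithium (ICH2Cl, MeLi·LiBr, THF, −78 °C), a small and very fast carbenoid, adds to the carbonyl and closes to the spiro-epoxide F3. A Meinwald rearrangement (BF3·OEt2, CH2Cl2, −78 °C) then shifts hydride to give the aldehyde. The route is rejoined at 16, which goes on to the hydrazone as in step 11.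

**Further compounds**
F1 | step 15 | vinylogous acid, 3-hydroxy analogue of 26 (enol form) | CC[C@@H]1[C@H](C)[C@H](c2cc(OC)c(OC)cc2OC)[C@@H](C)[C@H](c2cc(OC)c(OC)cc2OC)[C@]12C=C(OC)C(O)=CC2=O
F2 | step 14 | spiro (C6) epimer of 26 | CC[C@@H]1[C@H](C)[C@H](c2cc(OC)c(OC)cc2OC)[C@@H](C)[C@H](c2cc(OC)c(OC)cc2OC)[C@@]12C=C(OC)C(OC)=CC2=O
F3 | step 10 | spiro-epoxide of 14 (1-oxaspiro[2.5]octane; epoxide carbon configuration inconsequential) | CC[C@@H]1[C@H](C)[C@H](c2cc(OC)c(OC)cc2OC)[C@@H](C)[C@H](c2cc(OC)c(OC)cc2OC)C12CO2
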